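**Retrosynthetic overview**
1. Dichrostachine A (26) ⇒ last-step Diels–Alder union (cyclohexene ring; C12–C and C15–C bonds) of the labdane triene diol 17 with the chromonyl methoxyquinone 25, itself from chalcone → flavone 22 → oxidative demethylation.
2. 17 ⇒ trans-decalin 11: both labdane carbocycles come from one intramolecular Diels–Alder reaction of acyclic 10 that forms C1–C2 and C5–C10; ring A is the new cyclohexene, ring B is closed by the tether C6–C9.
3. Enabling feature: in ring A the quaternary C10 (Me-20) carries the C1 methylene, so C1=C10(Me) is an isopropenyl group on C9 (the stereocentre of (R)-carvone), and C2–C3–C4(Me-19)–C5 is a 2-oxy-3-methylbutadiene; the cis-1,3 pair 7β-O/9β-chain on ring B fixes the tether chair, and the C3=C4 enol ether left behind installs C18 at C4.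
4. 10 ⇐ (R)-carvone: epoxide/Eschenmoser–Tanabe fragmentation (C9 plus a but-2-ynyl chain, the masked C11–C16 diene), α-methylenation (C8=C17), vinylogous Mukaiyama aldol (C7–OH, C3–C6), methyl ketone (C2), double silylation.
5. Ring order: rings A and B together (step 9), chromone pyranone ring (step 17), cyclohexene ring fused to the enedione (step 20).

Key step: step 9

Remark: terpenoid carbons carry labdane numbers (C1–C20) throughout; the C12 configuration of the target corresponds to addition of the (12E)-diene with the chromone endo and the quinone ring exo, and the last step is planned for that mode.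

Step 1
Reactants: 1 (R)-(−)-carvone
Product: 2 (1R,4R,6R)-1-methyl-4-(prop-1-en-2-yl)-7-oxabicyclo[4.1.0]heptan-2-one
Conditions: 30% H2O2, NaOH (aq.), MeOH, 0 °C
Reagents that add atoms: hydrogen peroxide, OO
Why: Weitz–Scheffer nucleophilic epoxidation is selective for the electron-poor enone double bond and leaves the isopropenyl group, and hydroperoxide adds anti to the isopropenyl group, so the two epoxide centres (destroyed again in step 2) are trans to it.

Step 2
Reactants: 2 carvone epoxide
Product: 3 (3S)-3-(prop-1-en-2-yl)hept-5-ynal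
Conditions: TsNHNH2, AcOH, CH2Cl2, −20 °C → rt
Reagents that add atoms: none
Why: Eschenmoser–Tanabe fragmentation of the epoxy tosylhydrazone, with loss of N2 and sulfinate, gives the aldehyde and the methyl alkyne, and the isopropenyl-bearing centre (later C9) is not touched.

Step 3
Reactants: 3 (3S)-3-(prop-1-en-2-yl)hept-5-ynal
Product: 4 (3R)-2-methylidene-3-(prop-1-en-2-yl)hept-5-ynal
Conditions: [CH2=NMe2]I, Et3N, CH2Cl2, rt
Reagents that add atoms: N,N-dimethylmethyleneiminium iodide, C=[N+](C)C.[I-]
Why: Mannich reaction of the aldehyde followed by E1cB loss of dimethylamine gives the 2-methylidene aldehyde (later C8=C17) without an amine catalyst that could move the double bond into conjugation, and the β-stereocentre of 3 is not enolisable and keeps its configuration.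

Step 4
Reactants: 5 methyl tiglate
Product: 6 tert-butyl[(1-methoxy-2-methylbuta-1,3-dien-1-yl)oxy]dimethylsilane
Conditions: LiN(iPr)2, DMPU, THF, −78 °C; TBSCl
Reagents that add atoms: tert-butyldimethylsilyl chloride, CC(C)(C)[Si](C)(C)Cl
Why: γ-Deprotonation of the enoate and O-silylation of the extended enolate give the vinylketene silyl acetal, whose acetal geometry is of no consequence for step 5.

Step 5
Reactants: 4 (3R)-2-methylidene-3-(prop-1-en-2-yl)hept-5-ynal; 6 vinylketene silyl acetal
Product: 7 methyl (2E,5S,7R)-5-hydroxy-2-methyl-6-methylidene-7-(prop-1-en-2-yl)undec-2-en-9-ynoate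
Conditions: (4R)-4-(1H-indol-3-ylmethyl)-2-phenyl-3-tosyl-1,3,2-oxazaborolidin-5-one (1 equiv), iPrOH, EtCN, −78 °C
Reagents that add atoms: none
Why: Vinylogous Mukaiyama aldol reaction in which the boron Lewis acid activates the aldehyde, the silyl dienolate attacks through its γ-carbon and the α-methyl group enforces the (2E)-enoate; the D-tryptophan-derived Lewis acid is expected to shield the Re face so that Si-face attack sets the (5S)-carbinol (later C7) against the weak bias of the remote allylic centre (the L-tryptophan reagent would be taken if the sense were opposite), and isopropanol takes up the silyl group.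

Step 6
Reactants: 7 hydroxy enoate
Product: 8 (2E,5S,7R)-5-hydroxy-N-methoxy-N,2-dimethyl-6-methylidene-7-(prop-1-en-2-yl)undec-2-en-9-ynamide
Conditions: MeNH(OMe)·HCl, iPrMgCl, THF, −20 → 0 °C
Reagents that add atoms: N,O-dimethylhydroxylamine hydrochloride, CNOC.Cl
Why: Aminolysis of the ester by the magnesium amide of N,O-dimethylhydroxylamine gives the N-methoxy-N-methylamide, and the magnesium alkoxide of the free hydroxyl is inert and no stereocentre is touched.

Step 7
Reactants: 8 N-methoxy-N-methylamide
Product: 9 (3E,6S,8R)-6-hydroxy-3-methyl-7-methylidene-8-(prop-1-en-2-yl)dodec-3-en-10-yn-2-one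
Conditions: MeMgBr, THF, −78 → 0 °C
Reagents that add atoms: methylmagnesium bromide, C[Mg]Br
Why: Grignard addition to the N-methoxy-N-methylamide stops at the chelated tetrahedral intermediate, which gives the methyl ketone (C2 and C3) on work-up without over-addition.

Step 8
Reactants: 9 hydroxy enone
Product: 10 (3E,6S,8R)-2,6-bis[(tert-butyldimethylsilyl)oxy]-3-methyl-7-methylidene-8-(prop-1-en-2-yl)dodeca-1,3-dien-10-yne
Conditions: TBSOTf (2.5 equiv), Et3N, CH2Cl2, −78 → 0 °C
Reagents that add atoms: tert-butyldimethylsilyl trifluoromethanesulfonate, CC(C)(C)[Si](C)(C)OS(=O)(=O)C(F)(F)F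
Why: Silylation of the alcohol and soft enolisation of the methyl ketone (O-silylation, then removal of an acetyl proton by Et3N) give in one operation the cross-conjugated 2-silyloxy diene, the kinetic regioisomer, with the (3E) geometry that places the tether trans to the vinyl group as the cycloaddition requires.

Step 9
Reactants: 10 bis-silylated acyclic trienyne
Product: 11 (5R,7S,9R,10R)-3,7-bis(TBS-oxy)-14,15,18-trinorlabda-3,8(17)-dien-12-yne (trans-decalin silyl enol ether)
Conditions: toluene (0.005 M), BHT, Et3N (0.1 equiv), base-washed sealed tube, 185 °C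
Reagents that add atoms: none
Why: Thermal, concerted intramolecular Diels–Alder reaction in which the 2-silyloxy-3-methyl diene C2=C3–C4=C5 adds across the isopropenyl dienophile C10=C1, forming C1–C2 and C5–C10, so that ring A closes as the new cyclohexene (silyl enol ether at C3=C4) and ring B closes as the ring of the four-atom tether C6–C9. The closest known reaction type is the thermal cycloaddition of unactivated 1,7,9-decatrienes with a 1,1-disubstituted dienophile, which gives angular-methyl trans-decalins of the eudesmane kind. Ring A closes in the [4+2] mode and ring B through a chair-like tether that lies exo while the dienophile methyl lies endo, which leads to the trans ring fusion; the 4-methyl group on the diene carbon next to the tether raises the energy of the tether-endo (cis-fused) arrangement by eclipsing with C6–H. The new stereocentres C5 and quaternary C10 are controlled by C7 and C9, because the 7-silyloxy and 9-butynyl groups are cis-1,3 and both equatorial in only one chair (the other chair would make them 1,3-diaxial), and this chair delivers the diene to the face that gives 5α-H and 10β-methyl. The step needs site selectivity among four π-systems, and tether length secures it: only the isopropenyl group is reached through four atoms, whereas the exocyclic methylene (two atoms) and the alkyne (five atoms, seven-membered ring) cannot compete; BHT and base protect the silyl dienol ether during heating.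

Step 10
Reactants: 11 trans-decalin silyl enol ether
Product: 13 (5R,7S,9R,10R,12E)-3,7-bis(TBS-oxy)-18-norlabda-3,8(17),12,14-tetraene, via alkenylzirconocene chloride 12 (not isolated)
Conditions: Cp2Zr(H)Cl (1.6 equiv), THF, rt → 40 °C; then CH2=CHBr, ZnCl2, Pd(PPh3)4 (5 mol %), THF, rt
Reagents that add atoms: vinyl bromide, C=CBr; Cp2Zr(H)Cl, [H][Zr](Cl)(C1C=CC=C1)C1C=CC=C1 (its zirconium, chlorine and cyclopentadienyl atoms stay only in 12)
Why: Hydrozirconation of the methyl alkyne is a syn addition that, after equilibration with a small excess of reagent, places zirconium on the less hindered methyl-bearing C13 (the alkyne reacts faster than the hindered 1,1-disubstituted C8=C17 alkene and the tetrasubstituted enol ether), and Negishi coupling with vinyl bromide after transmetalation to zinc proceeds with retention to give the (12E)-diene.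

Step 11
Reactants: 13 (12E)-diene silyl enol ether
Product: 14 (4R,5R,7S,9R,10R,12E)-7-(TBS-oxy)-18-hydroxylabda-8(17),12,14-trien-3-one
Conditions: 37% aq. HCHO, Sc(OTf)3 (10 mol %), THF, rt
Reagents that add atoms: formaldehyde, C=O
Why: Mukaiyama aldol reaction of the regiodefined tetrasubstituted silyl enol ether with aqueous formaldehyde builds the C4 quaternary centre, and formaldehyde approaches C4 from the α-face, away from the axial 10β-methyl group (1,3-diaxial), so the hydroxymethyl group becomes 4α (equatorial, C18) and the methyl group 4β.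

Step 12
Reactants: 14 18-hydroxy-3-ketone
Product: 15 C3 p-toluenesulfonylhydrazone of 14
Conditions: TsNHNH2, EtOH, 60 °C
Reagents that add atoms: p-toluenesulfonyl hydrazide, Cc1ccc(cc1)S(=O)(=O)NN
Why: Condensation of the only ketone with the sulfonyl hydrazide gives the tosylhydrazone, the quaternary C4 cannot epimerise, and the near-neutral conditions avoid retro-aldol cleavage.

Step 13
Reactants: 15 tosylhydrazone
Product: 16 (4R,5R,7S,9R,10S,12E)-7-(TBS-oxy)labda-8(17),12,14-trien-18-ol
Conditions: catecholborane (4 equiv), CHCl3, 0 °C → rt; NaOAc·3H2O, reflux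
Reagents that add atoms: none
Why: Reductive deoxygenation of a tosylhydrazone (hydride delivery to C=N, then acetate-induced loss of sulfinate and of N2 from the diazene) turns C3 into CH2 under conditions that leave the diene, the exocyclic methylene and the silyl ether alone.

Step 14
Reactants: 16 7-O-TBS triene-18-ol
Product: 17 (4R,5R,7S,9R,10S,12E)-labda-8(17),12,14-triene-7,18-diol (7β-OH)
Conditions: Bu4NF, THF, 45 °C
Reagents that add atoms: none
Why: Fluoride cleavage of the secondary allylic silyl ether frees the 7β-hydroxyl group without touching a stereocentre.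

Step 15
Reactants: 18 2',4',6'-trihydroxyacetophenone
Product: 19 1-[2,4-bis(benzyloxy)-6-hydroxyphenyl]ethan-1-one
Conditions: BnBr (2.1 equiv), K2CO3, DMF, rt
Reagents that add atoms: benzyl bromide, BrCc1ccccc1
Why: Williamson etherification with two equivalents of halide benzylates two hydroxyls and leaves the one hydrogen-bonded to the acetyl group, the least nucleophilic, free.

Step 16
Reactants: 19 bis-benzyl acetophenone; 20 2,4,5-trimethoxybenzaldehyde
Product: 21 (2E)-1-[2,4-bis(benzyloxy)-6-hydroxyphenyl]-3-(2,4,5-trimethoxyphenyl)prop-2-en-1-one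
Conditions: KOH, EtOH/H2O, rt
Reagents that add atoms: none
Why: Claisen–Schmidt (crossed aldol) condensation of the acetophenone enolate with the non-enolisable aldehyde, followed by dehydration, gives the (E)-chalcone.

Step 17
Reactants: 21 chalcone
Product: 22 5,7-bis(benzyloxy)-2-(2,4,5-trimethoxyphenyl)-4H-chromen-4-one
Conditions: I2 (10 mol %), DMSO, 120 °C
Reagents that add atoms: none
Why: Iodine-catalysed oxidative cyclisation of a 2'-hydroxychalcone (oxa-Michael closure, α-iodination, loss of HI, reoxidation of iodide by DMSO) closes the pyranone ring and gives the flavone.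

Step 18
Reactants: 22 flavone
Product: 23 2-[5,7-bis(benzyloxy)-4-oxo-4H-chromen-2-yl]-5-methoxycyclohexa-2,5-diene-1,4-dione
Conditions: (NH4)2Ce(NO3)6 (2.5 equiv), MeCN/H2O, 0 °C
Reagents that add atoms: water, O
Why: Oxidative demethylation of the electron-rich 1,2,4-trimethoxyaryl ring (two one-electron oxidations with attack of water) converts the para-related 2'- and 5'-methoxy carbons into the quinone carbonyls and keeps the 4'-methoxy group as the vinylogous ester, while the benzyl ethers and the electron-poor chromone are not oxidised.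

Step 19
Reactants: 23 benzyl-protected quinone
Product: 24 2-(2,5-dihydroxy-4-methoxyphenyl)-5,7-dihydroxy-4H-chromen-4-one
Conditions: H2 (1 atm), Pd/C (10% Pd on carbon), THF/MeOH, rt
Reagents that add atoms: none
Why: Catalytic hydrogenolysis cleaves both benzyl ethers and reduces the quinone to the hydroquinone in the same operation, while the chromone double bond, part of a vinylogous ester, is reduced much more slowly.

Step 20
Reactants: 24 hydroquinone flavone; 17 labdatriene diol
Product: 26 dichrostachine A, via quinone 25 (not isolated)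
Conditions: Ag2O, Na2SO4, THF, rt, dark; filter; then 17 (1 equiv), THF/toluene (0.5 M), 45 °C, dark
Reagents that add atoms: none
Why: Mild oxidation gives quinone 25, which undergoes an intermolecular Diels–Alder reaction at its chromonyl-substituted double bond (the methoxy-bearing one is deactivated as a vinylogous ester) with the (12E)-diene; the unsubstituted terminus C15, the more nucleophilic end of a 1-alkyl diene, should bond to the quinone CH that is the δ-carbon of the chromone dienone so that C12 joins the carbon that becomes quaternary, suprafacial addition sets the cis fusion, the C12 configuration relative to the fusion requires the chromone rather than the quinone ring to lie endo under the diene, and the configuration of the new triad relative to the labdane requires attack anti to C9 in the C9–C11 rotamer with C12 anti to C8; the substrates bias these last two choices only weakly, so the endo/exo and facial isomers are the expected co-products and the target should be separated from them by HPLC.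

**Compound list**
1 | (R)-(−)-carvone, (5R)-2-methyl-5-(prop-1-en-2-yl)cyclohex-2-en-1-one | CC1=CC[C@H](CC1=O)C(C)=C | starting material
2 | (1R,4R,6R)-1-methyl-4-(prop-1-en-2-yl)-7-oxabicyclo[4.1.0]heptan-2-one (epoxide trans to isopropenyl) | C[C@@]12O[C@@H]1C[C@H](CC2=O)C(C)=C | intermediate
3 | (3S)-3-(prop-1-en-2-yl)hept-5-ynal | CC#CC[C@@H](CC=O)C(C)=C | intermediate
4 | (3R)-2-methylidene-3-(prop-1-en-2-yl)hept-5-ynal | CC#CC[C@@H](C(=C)C=O)C(C)=C | intermediate
5 | methyl tiglate, methyl (2E)-2-methylbut-2-enoate | C/C=C(\C)C(=O)OC | starting material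
6 | tert-butyl[(1-methoxy-2-methylbuta-1,3-dien-1-yl)oxy]dimethylsilane (mixture of acetal geometries) | C=CC(C)=C(OC)O[Si](C)(C)C(C)(C)C | intermediate
7 | methyl (2E,5S,7R)-5-hydroxy-2-methyl-6-methylidene-7-(prop-1-en-2-yl)undec-2-en-9-ynoate | COC(=O)/C(C)=C/C[C@H](O)C(=C)[C@H](CC#CC)C(C)=C | intermediate
8 | (2E,5S,7R)-5-hydroxy-N-methoxy-N,2-dimethyl-6-methylidene-7-(prop-1-en-2-yl)undec-2-en-9-ynamide | CON(C)C(=O)/C(C)=C/C[C@H](O)C(=C)[C@H](CC#CC)C(C)=C | intermediate
9 | (3E,6S,8R)-6-hydroxy-3-methyl-7-methylidene-8-(prop-1-en-2-yl)dodec-3-en-10-yn-2-one | CC(=O)/C(C)=C/C[C@H](O)C(=C)[C@H](CC#CC)C(C)=C | intermediate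
10 | (3E,6S,8R)-2,6-bis[(tert-butyldimethylsilyl)oxy]-3-methyl-7-methylidene-8-(prop-1-en-2-yl)dodeca-1,3-dien-10-yne | C=C(O[Si](C)(C)C(C)(C)C)/C(C)=C/C[C@H](O[Si](C)(C)C(C)(C)C)C(=C)[C@H](CC#CC)C(C)=C | intermediate
11 | (5R,7S,9R,10R)-3,7-bis(TBS-oxy)-14,15,18-trinorlabda-3,8(17)-dien-12-yne (trans-decalin; 5α-H, 7β-OTBS, 9β-butynyl, 10β-Me) | C=C1[C@@H](O[Si](C)(C)C(C)(C)C)C[C@H]2C(C)=C(O[Si](C)(C)C(C)(C)C)CC[C@]2(C)[C@H]1CC#CC | intermediate
12 | alkenylzirconocene chloride from 11 (Cp2ZrCl on C13, H on C12, syn) | C=C1[C@@H](O[Si](C)(C)C(C)(C)C)C[C@H]2C(C)=C(O[Si](C)(C)C(C)(C)C)CC[C@]2(C)[C@H]1C/C=C(\C)[Zr](Cl)(C1C=CC=C1)C1C=CC=C1 | intermediate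
13 | (5R,7S,9R,10R,12E)-3,7-bis(TBS-oxy)-18-norlabda-3,8(17),12,14-tetraene | C=C1[C@@H](O[Si](C)(C)C(C)(C)C)C[C@H]2C(C)=C(O[Si](C)(C)C(C)(C)C)CC[C@]2(C)[C@H]1C/C=C(\C)C=C | intermediate
14 | (4R,5R,7S,9R,10R,12E)-7-(TBS-oxy)-18-hydroxylabda-8(17),12,14-trien-3-one (4α-CH2OH, 4β-Me) | C=C1[C@@H](O[Si](C)(C)C(C)(C)C)C[C@H]2[C@](C)(CO)C(=O)CC[C@]2(C)[C@H]1C/C=C(\C)C=C | intermediate
15 | C3 p-toluenesulfonylhydrazone of 14 (4S,5R,7S,9R,10S by the sequence rule, same spatial arrangement) | C=C1[C@@H](O[Si](C)(C)C(C)(C)C)C[C@H]2[C@](C)(CO)C(=NNS(=O)(=O)c3ccc(C)cc3)CC[C@]2(C)[C@H]1C/C=C(\C)C=C | intermediate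
16 | (4R,5R,7S,9R,10S,12E)-7-(TBS-oxy)labda-8(17),12,14-trien-18-ol | C=C1[C@@H](O[Si](C)(C)C(C)(C)C)C[C@H]2[C@](C)(CO)CCC[C@]2(C)[C@H]1C/C=C(\C)C=C | intermediate
17 | (4R,5R,7S,9R,10S,12E)-labda-8(17),12,14-triene-7,18-diol (7β-OH) | C=C1[C@@H](O)C[C@H]2[C@](C)(CO)CCC[C@]2(C)[C@H]1C/C=C(\C)C=C | intermediate
18 | 2',4',6'-trihydroxyacetophenone | CC(=O)c1c(O)cc(O)cc1O | starting material
19 | 1-[2,4-bis(benzyloxy)-6-hydroxyphenyl]ethan-1-one | CC(=O)c1c(O)cc(OCc2ccccc2)cc1OCc1ccccc1 | intermediate
20 | 2,4,5-trimethoxybenzaldehyde | COc1cc(OC)c(C=O)cc1OC | starting material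
21 | (2E)-1-[2,4-bis(benzyloxy)-6-hydroxyphenyl]-3-(2,4,5-trimethoxyphenyl)prop-2-en-1-one | COc1cc(OC)c(/C=C/C(=O)c2c(O)cc(OCc3ccccc3)cc2OCc2ccccc2)cc1OC | intermediate
22 | 5,7-bis(benzyloxy)-2-(2,4,5-trimethoxyphenyl)-4H-chromen-4-one | COc1cc(OC)c(cc1OC)-c1cc(=O)c2c(OCc3ccccc3)cc(OCc3ccccc3)cc2o1 | intermediate
23 | 2-[5,7-bis(benzyloxy)-4-oxo-4H-chromen-2-yl]-5-methoxycyclohexa-2,5-diene-1,4-dione | COC1=CC(=O)C(=CC1=O)c1cc(=O)c2c(OCc3ccccc3)cc(OCc3ccccc3)cc2o1 | intermediate
24 | 2-(2,5-dihydroxy-4-methoxyphenyl)-5,7-dihydroxy-4H-chromen-4-one | COc1cc(O)c(cc1O)-c1cc(=O)c2c(O)cc(O)cc2o1 | intermediate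
25 | 2-(5,7-dihydroxy-4-oxo-4H-chromen-2-yl)-5-methoxycyclohexa-2,5-diene-1,4-dione | COC1=CC(=O)C(=CC1=O)c1cc(=O)c2c(O)cc(O)cc2o1 | intermediate
26 | dichrostachine A | C=C1[C@@H](O)C[C@H]2[C@](C)(CO)CCC[C@]2(C)[C@H]1C[C@@H]1C(C)=CC[C@H]2C(=O)C(OC)=CC(=O)[C@@]12c1cc(=O)c2c(O)cc(O)cc2o1 | target

**Step count and risks**
Total step count: 20. Longest linear sequence: 14 steps (1, 2, 3, 5–14, 20, from (R)-carvone).

Steps most likely to fail:

1. Step 20. The cycloaddition may take the quinone-endo course and the other diene face (poor endo/exo and π-facial selectivity), and regiocontrol between the two dienophile carbons may erode. The fallback sets out from 25 and comes back at 26. Quinone 25 is treated with BF3·OEt2 in CH2Cl2 to give the difluoroboron chelate F1 of its 5-hydroxy-4-oxo unit, an isolable and strongly electron-poor acceptor in which the chelated chromone becomes the dominant activating and endo-orienting group and polarises the quinone CH. Cycloaddition of F1 with 17 at room temperature should give the chelated adduct F2, from which the facial isomer is removed by chromatography. Mild hydrolysis of the chelate (NaOAc, aqueous MeOH, 40 °C) returns 26.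

2. Step 9. The silyl dienol ether may be lost (hydrolysis or silyl transfer) during the long heating before cyclisation, and the trans preference may erode at the higher temperature then needed. The fallback sets out from 9 and comes back at 11. Alcohol 9 is silylated at O7 only (TBSCl, imidazole, DMF) to give the silyloxy enone F3. Kinetic enolisation (KN(SiMe3)2, THF, −78 °C) and O-acetylation with Ac2O give the 2-acetoxy diene F4, an enol ester that tolerates 200 °C and traces of acid. Its intramolecular Diels–Alder reaction in toluene at 200 °C should give the enol acetate F5. Cleavage of the enol acetate with two equivalents of MeLi releases the regiodefined C3/C4 lithium enolate, which is silylated (TBSCl, HMPA) to 11.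

3. Step 5. Facial discrimination at the aldehyde by the boron Lewis acid may be insufficient, giving a mixture at C7. The fallback sets out from 17, obtained together with its 7-epimer when the mixture is carried through steps 6–14 (the cycloaddition is steered mainly by C9), and comes back at 17. MnO2 in CH2Cl2 oxidises only the allylic 7-hydroxyl of both epimers to the single 7-oxo compound F6. Luche reduction (NaBH4, CeCl3·7H2O, MeOH, −78 °C) delivers hydride axially from the α-face to give the equatorial 7β-alcohol 17, so the configuration is set by the substrate instead of by the reagent.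

Further compounds
F1 | step 20 | difluoroboron chelate of quinone 25 (O5–BF2–O4 six-membered chelate) | COC1=CC(=O)C(=CC1=O)C1=CC2=[O+][B-](F)(F)Oc3cc(O)cc(O1)c23
F2 | step 20 | difluoroboron chelate of dichrostachine A | C=C1[C@@H](O)C[C@H]2[C@](C)(CO)CCC[C@]2(C)[C@H]1C[C@@H]1C(C)=CC[C@H]2C(=O)C(OC)=CC(=O)[C@@]12C1=CC2=[O+][B-](F)(F)Oc3cc(O)cc(O1)c23
F3 | step 9 | (3E,6S,8R)-6-[(tert-butyldimethylsilyl)oxy]-3-methyl-7-methylidene-8-(prop-1-en-2-yl)dodec-3-en-10-yn-2-one | CC(=O)/C(C)=C/C[C@H](O[Si](C)(C)C(C)(C)C)C(=C)[C@H](CC#CC)C(C)=C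
F4 | step 9 | (3E,6S,8R)-6-[(tert-butyldimethylsilyl)oxy]-3-methyl-7-methylidene-8-(prop-1-en-2-yl)dodeca-1,3-dien-10-yn-2-yl acetate | C=C(OC(C)=O)/C(C)=C/C[C@H](O[Si](C)(C)C(C)(C)C)C(=C)[C@H](CC#CC)C(C)=C
F5 | step 9 | (5R,7S,9R,10R)-7-(TBS-oxy)-14,15,18-trinorlabda-3,8(17)-dien-12-yn-3-yl acetate (trans-decalin enol acetate) | C=C1[C@@H](O[Si](C)(C)C(C)(C)C)C[C@H]2C(C)=C(OC(C)=O)CC[C@]2(C)[C@H]1CC#CC
F6 | step 5 | (12E)-18-hydroxylabda-8(17),12,14-trien-7-one | C=C1C(=O)C[C@H]2[C@](C)(CO)CCC[C@]2(C)[C@H]1C/C=C(\C)C=C
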